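Assumption: the target has no stereocentre, so it is made as the single achiral compound drawn; acid 1 and alcohol 2 are taken as bought.

**Retrosynthetic overview**
1. Target 4 ⇒ acid 1 + alcohol 2, one disconnection at the ester O–CH2 (alkyl–oxygen) bond.
2. Forward, the carboxylate of 1 attacks C1 of 2 after the alcohol is activated catalytically as an alkoxyphosphonium. The catalyst is 2-[(diphenylphosphoryl)methyl]phenol, O=P(Cc1ccccc1O)(c1ccccc1)c1ccccc1, and water is the only by-product.
3. The acyl carbon is never made electrophilic, so the free catechol needs no protecting group.
4. No ring is formed (the arene comes with 1).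

**Step 1**
Reactants: 1 3-(3,4-dihydroxyphenyl)propanoic acid (dihydrocaffeic acid); 2 hexadecan-1-ol (cetyl alcohol)
Product: 4 hexadecyl 3-(3,4-dihydroxyphenyl)propanoate, via hexadecyloxyphosphonium carboxylate ion pair 3 (not isolated)
Conditions: 1 (1.0 equiv), 2 (1.05 equiv), 2-[(diphenylphosphoryl)methyl]phenol (15 mol%), xylenes (0.25 M), reflux (ca. 140 °C), Dean–Stark, N2, 24–48 h
Reagents that add atoms: none
Why: Proposed new method: redox-neutral phosphine-oxide (P(V)) catalysed dehydrative O-alkylation of a weakly acidic (pKa about 4.5) aliphatic acid that carries a free catechol, in which acid 1 protonates the P=O of the catalyst, the ortho-phenol arm closes onto phosphorus with loss of water (taken out in the trap) to give a five-membered cyclic aryloxyphosphonium carboxylate, alcohol 2 opens this to the hexadecyloxyphosphonium ion pair 3, and the carboxylate (the only anion present, since the catechol OH groups are about five pKa units less acidic) attacks the unhindered primary O–CH2 carbon in an SN2 step that forms the ester C–O bond and returns the phosphine oxide, so the catechol cannot be acylated or oligomerised and no stereocentre is formed; the closest known reaction types are the phosphine-oxide-catalysed redox-neutral Mitsunobu-type substitution of alcohols, demonstrated mainly with strongly acidic pronucleophiles such as nitrobenzoic acids and not with free catechols, and the stoichiometric Mitsunobu esterification, which is known to select the carboxyl group of phenolic acids over their phenols.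

**Compound list**
1 | 3-(3,4-dihydroxyphenyl)propanoic acid (dihydrocaffeic acid) | OC(=O)CCc1ccc(O)c(O)c1 | starting material
2 | hexadecan-1-ol (cetyl alcohol) | CCCCCCCCCCCCCCCCO | starting material
3 | (hexadecyloxy)(2-hydroxybenzyl)diphenylphosphonium 3-(3,4-dihydroxyphenyl)propanoate (ion pair of the activated alcohol and the carboxylate) | CCCCCCCCCCCCCCCCO[P+](Cc1ccccc1O)(c1ccccc1)c1ccccc1.[O-]C(=O)CCc1ccc(O)c(O)c1 | intermediate
4 | hexadecyl 3-(3,4-dihydroxyphenyl)propanoate | CCCCCCCCCCCCCCCCOC(=O)CCc1ccc(O)c(O)c1 | target

**Totals**
Total step count: 1. Longest linear sequence: 1 step.

**Steps most likely to fail**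
The route has a single step, so only one can be listed.

Step 1 (the proposed new method). Risks:
- Turnover may be slow, because closing the catalyst to the cyclic phosphonium depends on the acid strength of the pronucleophile and 1 is a weak acid.
- The catechol may tie up phosphorus reversibly as aryloxyphosphonium or spirophosphorane species.
- Minor O-hexadecylation of a phenol is possible.
- Acid 1 dissolves poorly in xylenes until it melts.

Slow, uncatalysed thermal esterification under the same water-removing conditions leads to the same product 4, so partial failure of the catalytic cycle still gives some 4.

Fallback (known chemistry, stoichiometric pre-activation of the alcohol in place of catalysis): it sets out from 2 and 1 and comes back to the route at 4. Alcohol 2 is converted into hexadecyl methanesulfonate F1 (MsCl, Et3N, CH2Cl2, 0 °C). Acid 1 is then stirred with KHCO3 (1.1 equiv) and hexadecyl methanesulfonate F1 (1.0 equiv) in DMF at 60 °C under N2. Bicarbonate deprotonates only the carboxyl group, and the carboxylate displaces the mesylate to give 4 directly with the catechol left free.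

**Further compounds**
F1 | step 1 | hexadecyl methanesulfonate | CCCCCCCCCCCCCCCCOS(C)(=O)=O
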